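in all of them: free catalyst 2.5 mol%

|  | substrate | gas phase | remark | time |
|---|---|---|---|---|
| ochre | 25 mM | 3 mM (held) | run made earlier |  |
| blue | 40 mM | 3 mM (held) | run made earlier |  |
| flask | 18 mM | 3.0 mM (held) |  | 8.0 h |

| run | time / h | product / % | substrate / % |
|---|---|---|---|
| ochre | 0.667 | 15.2 | 86.7 |
| ochre | 1.00 | 18.6 | 80.4 |
| ochre | 1.33 | 22.9 | 76.2 |
| ochre | 2.50 | 32.8 | 68.6 |
| ochre | 3.00 | 33.8 | 65.1 |
| ochre | 5.00 | 43.3 | 54.2 |
| ochre | 8.00 | 50.2 | 49.6 |
| blue | 1.00 | 18.9 | 80.3 |
| blue | 2.50 | 33.6 | 68.5 |
| blue | 3.00 | 35.0 | 63.7 |
| blue | 5.00 | 43.0 | 55.9 |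
| blue | 6.00 | 47.4 | 50.7 |
| blue | 8.00 | 50.6 | 47.4 |

(standard deviation of a reading: 1 percentage point)

- at the start none of the gas is dissolved
- the analysis behind the earlier runs scatters by 1 percentage point, standard deviation
- on the list of suspects stand: 2 free catalyst -> spent catalyst; substrate + dissolved gas + free catalyst -> free catalyst + product; gas phase <-> dissolved gas; dissolved gas -> decomposed reagent
- the reaction counts as stopped when no species that holds the substrate changes by six tenths of a point or more over the second half of the time

1. which holds at 8.0 h: what has brought the reaction to rest, or that it has not come to rest (all of the substrate has reacted / no working catalyst is left / it is still moving)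
2. the product standing at 8.0 h, as a percentage of the substrate charged

1. The easy step is a division: product percent over catalyst loading. That is the turnover number, the rounds made per catalyst charged: 20.1 in the ochre run at 8.00 h, and 20.2 in the blue run at 8.00 h.

2. Is one number enough? The blue run starts with 1.00 mM of free catalyst, more than the 0.625 mM of the ochre run, yet the turnover numbers agree, and they agree earlier too: 7.44 and 7.56 at 1.00 h. But this flask starts at 0.450 mM, below both runs, so we carry the number outside the range where it was read.

3. We commit anyway: this flask has the same loading, 2.5 mol%, and is read at the same time, 8.0 h, so 20.1 turnovers give 50.2 % product. The ochre run still gained 6.9 percentage points from 5.00 h to 8.00 h, so we expect this flask to be still moving.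

4. The forecast says it is still moving and 46.5 %, lower than our figure, holding that “18 mM lies on the low side” of a maximum in percent rate.

5. The flask gives it is still moving and 49.5 %, which is 19.8 turnovers.

    2 free catalyst → spent catalyst (k = 0.464 /M/s)
    substrate + dissolved gas + free catalyst → free catalyst + product (k = 99.1 /M²/s)
    gas phase ⇌ dissolved gas, rate k3*(csat - [dissolved gas]) (kL = 0.00179 /s)
    dissolved gas → decomposed reagent (k = 2.21 × 10⁻⁵ /s)

6. A neighbouring flask with 11 mM of substrate keeps the loading, so the same reckoning again says 50.2 %. At 8.00 h that neighbour stands at 45.3 %, which is 18.1 turnovers.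

(All runs come from a simulation for an exercise; the scatter is artificial.)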